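The cis-dihydrobenzofuran is cut at C2–C3. C2 is a benzylic ether carbon (O1–C2H–aryl), so this bond can come from insertion of a C3 rhodium carbenoid (aryl diazoacetate on C3a of the benzo ring) into a C–H bond of an O1-bound 4-benzyloxy-3-methoxybenzyl ether. One catalyst-controlled operation closes the ring (O1, C2, C3, C3a, C7a) and sets both centres, cis. The precursor is the complete furofuran carrying a 5-iodovanillin-derived aryl whose "protecting group" is that vanillyl ether and whose iodide is exchanged for the diazoacetate. The furofuran itself is made by a Ti(III) epoxide-opening radical cyclisation with iodine-mediated second closure from two vinyl carbinols.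

Key step: step 9

Remark on the target: the SMILES is read as drawn, i.e. a cis-(2S,3S) dihydrobenzofuran on a (+)-pinoresinol-type (7S,8R,7'S,8'R) furofuran.
Remark on the catalyst: the (R)-series phthaloyl-tert-leucinate dirhodium catalyst is assumed to deliver the (2S,3R) ester, by analogy with simple 2-(benzyloxy)aryl diazoacetates; the antipodal catalyst is equally accessible should a model run show the opposite sense.
Abbreviations: Ar1 = 4-{[4-(benzyloxy)-3-methoxybenzyl]oxy}-3-iodo-5-methoxyphenyl; Ar2 = 4-(benzyloxy)-3,5-dimethoxyphenyl. Lignan locants C7/C8/C9 (Ar1 side) and C7'/C8'/C9' (Ar2 side) are used for the furofuran; O1, C2, C3, C3a, C7a for the dihydrobenzofuran.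

Step 1
Reactants: 1 5-iodovanillin; 2 4-(benzyloxy)-3-methoxybenzyl alcohol
Product: 3 4-{[4-(benzyloxy)-3-methoxybenzyl]oxy}-3-iodo-5-methoxybenzaldehyde (Ar1-CHO)
Conditions: PPh3, DIAD, THF, 0 °C to rt
Reagents that add atoms: none
Why: Mitsunobu etherification; the acidic, hindered iodophenol is alkylated by the activated benzylic alcohol under neutral conditions that leave the aldehyde untouched.

Step 2
Reactants: 3 Ar1-CHO
Product: 4 (±)-1-Ar1-prop-2-en-1-ol
Conditions: vinylmagnesium bromide, THF, −78 °C; aq. NH4Cl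
Reagents that add atoms: vinylmagnesium bromide, C=C[Mg]Br
Why: Grignard 1,2-addition, which at −78 °C is faster than iodine–magnesium exchange; the carbinol is racemic and is resolved in step 3.

Step 3
Reactants: 4 (±)-1-Ar1-prop-2-en-1-ol
Product: 5 (R)-Ar1[(S)-oxiran-2-yl]methanol (erythro epoxy alcohol)
Conditions: Ti(OiPr)4 (0.2 equiv), D-(−)-DIPT (0.3 equiv), t-BuOOH (0.45 equiv), 4 Å MS, CH2Cl2, −20 °C
Reagents that add atoms: tert-butyl hydroperoxide, CC(C)(C)OO
Why: Sharpless kinetic resolution; with D-(−)-DIPT the (S)-alcohol is the fast-reacting enantiomer and is epoxidised on the face that gives the erythro (1R,2S) epoxy alcohol, while the (R)-alcohol stays behind, and stopping below half conversion secures the enantiopurity of the product.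

Step 4
Reactants: 6 4-(benzyloxy)-3,5-dimethoxybenzaldehyde (Ar2-CHO)
Product: 7 (±)-1-Ar2-prop-2-en-1-ol
Conditions: vinylmagnesium bromide, THF, −78 to 0 °C; aq. NH4Cl
Reagents that add atoms: vinylmagnesium bromide, C=C[Mg]Br
Why: Grignard 1,2-addition to the aldehyde; the stereocentre is lost in step 5.

Step 5
Reactants: 7 (±)-1-Ar2-prop-2-en-1-ol
Product: 8 (E)-3-Ar2-prop-2-en-1-yl bromide (cinnamyl bromide)
Conditions: PBr3 (0.4 equiv), Et2O, 0 °C; used at once
Reagents that add atoms: phosphorus tribromide, BrP(Br)Br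
Why: bromination with allylic transposition (SN2'/ion-pair collapse) should give the conjugated, thermodynamically preferred E-cinnamyl bromide.

Step 6
Reactants: 5 (R)-Ar1[(S)-oxiran-2-yl]methanol; 8 (E)-3-Ar2-prop-2-en-1-yl bromide
Product: 9 (S)-2-[(R)-Ar1{[(E)-3-Ar2-prop-2-en-1-yl]oxy}methyl]oxirane
Conditions: NaH, Bu4NI (cat.), THF, 0 °C
Reagents that add atoms: none
Why: Williamson etherification; the sodium alkoxide displaces the primary allylic bromide (SN2) at 0 °C faster than Payne rearrangement can occur, and C7 is not touched.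

Step 7
Reactants: 9 epoxy cinnamyl ether
Product: 11 (1S,3aR,4S,6aR)-1-Ar1-4-Ar2-tetrahydro-1H,3H-furo[3,4-c]furan, via benzylic iodide titanium alkoxide 10 (not isolated)
Conditions: Cp2TiCl2 (2.2 equiv), Zn dust, THF, rt, slow addition; then I2 (1.2 equiv), rt to 50 °C
Reagents that add atoms: none
Why: Ti(III) epoxide-opening radical cyclisation with radical-polar crossover; Cp2TiCl opens the oxirane to the secondary β-titanoxy radical at C8, whose 5-exo attack on the styrene through a chair-like transition state with Ar1 pseudo-equatorial should set C8 (trans to Ar1) and C8' (cis to CH2OTi), iodine turns the benzylic radical/titanium species into iodide 10, and the titanium alkoxide closes the second ring through the stabilised benzylic cation on the convex face to the exo-aryl, cis-fused bicycle; the oxirane stereocentre is erased and C7 alone relays the absolute configuration.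

Step 8
Reactants: 11 iodo-furofuran
Product: 12 ethyl 2-diazo-2-{2-[(4-benzyloxy-3-methoxybenzyl)oxy]-3-methoxy-5-[(1S,3aR,4S,6aR)-4-Ar2-tetrahydro-1H,3H-furo[3,4-c]furan-1-yl]phenyl}acetate
Conditions: ethyl diazoacetate (2 equiv), Pd(PPh3)4 (10 mol%), Ag2CO3 (0.5 equiv), Et3N, toluene, rt
Reagents that add atoms: ethyl diazoacetate, CCOC(=O)C=[N+]=[N-]
Why: palladium-catalysed cross-coupling of an aryl iodide with a diazoacetate C–H bond (oxidative addition, C–Pd bond formation at the diazo carbon with retention of N2, reductive elimination), silver carbonate taking up iodide; the donor/acceptor diazo ester is stable enough to isolate.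

Step 9
Reactants: 12 aryl diazoacetate
Product: 13 ethyl (2S,3R)-cis-2-[4-(benzyloxy)-3-methoxyphenyl]-5-[(1S,3aR,4S,6aR)-4-Ar2-tetrahydro-1H,3H-furo[3,4-c]furan-1-yl]-7-methoxy-2,3-dihydro-1-benzofuran-3-carboxylate
Conditions: Rh2(R-PTTL)4 (2 mol%), 4 Å MS, toluene/CH2Cl2, −78 to −50 °C, slow addition of 12
Reagents that add atoms: none
Why: Dinitrogen loss from 12 at the chiral dirhodium tetracarboxylate gives a donor/acceptor rhodium carbenoid at the future C3, which inserts through a concerted, asynchronous three-centre (hydride-transfer-like) transition state into one of the two diastereotopic C–H bonds of the O1-bound vanillyl methylene; the closest known reaction type is the cis-selective, enantioselective intramolecular C–H insertion of 2-(benzyloxy)aryl diazoacetates to 2-aryl-2,3-dihydrobenzofuran-3-carboxylates. The dihydrofuran ring (O1, C2, C3, C3a, C7a) is closed by this 1,5-C–H insertion, which forms the C2–C3 bond. C2 and C3 are created together: their cis relationship is kinetic (the aryl group on the inserting carbon turns away from the ligand wall and ends syn to the ester), and the absolute sense, (2S,3R), is imposed by the N-phthaloyl-(R)-tert-leucinate ligands, the furofuran centres being too remote to interfere. The step needs site selectivity among several benzylic ether C–H bonds and chemoselectivity against arene cyclopropanation and carbene dimerisation; only the vanillyl CH2 lies within 1,5-reach of the carbenoid and it is doubly activated (ether oxygen, electron-rich aryl), the donor/acceptor carbenoid is discriminating, and slow addition at low temperature suppresses bimolecular paths. The cis ester is kept away from base, because C3–H is acidic and the trans isomer is the thermodynamic one.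

Step 10
Reactants: 13 cis ester
Product: 14 {(2S,3S)-2-[4-(benzyloxy)-3-methoxyphenyl]-5-[(1S,3aR,4S,6aR)-4-Ar2-tetrahydro-1H,3H-furo[3,4-c]furan-1-yl]-7-methoxy-2,3-dihydro-1-benzofuran-3-yl}methanol
Conditions: DIBAL-H (3 equiv), CH2Cl2, −78 to −40 °C; Rochelle salt
Reagents that add atoms: none
Why: DIBAL-H ester reduction at low temperature under non-basic conditions, so that the acidic C3–H is not epimerised and the cis relationship should be kept (the descriptor at C3 changes to S only through the priority rules).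

Step 11
Reactants: 14 dibenzyl ether
Product: 15 4-[(2S,3S)-5-{(1S,3aR,4S,6aR)-4-(4-hydroxy-3,5-dimethoxyphenyl)tetrahydro-1H,3H-furo[3,4-c]furan-1-yl}-3-(hydroxymethyl)-7-methoxy-2,3-dihydro-1-benzofuran-2-yl]-2-methoxyphenol (CNP0126146.1)
Conditions: H2 (1 atm), 10% Pd/C, EtOAc, rt, stopped at full conversion
Reagents that add atoms: none
Why: hydrogenolysis of the two aryl benzyl ethers, which should be faster than cleavage of the cyclic dibenzylic ethers; neutral conditions avoid quinone-methide epimerisation at C2 of the liberated p-hydroxyphenyl unit.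

Compound list
1 | 5-iodovanillin (4-hydroxy-3-iodo-5-methoxybenzaldehyde) | O=Cc1cc(I)c(O)c(OC)c1 | starting material
2 | 4-(benzyloxy)-3-methoxybenzyl alcohol | OCc1ccc(OCc2ccccc2)c(OC)c1 | starting material
3 | 4-{[4-(benzyloxy)-3-methoxybenzyl]oxy}-3-iodo-5-methoxybenzaldehyde | O=Cc1cc(I)c(OCc2ccc(OCc3ccccc3)c(OC)c2)c(OC)c1 | intermediate
4 | (±)-1-(4-{[4-(benzyloxy)-3-methoxybenzyl]oxy}-3-iodo-5-methoxyphenyl)prop-2-en-1-ol | C=CC(O)c1cc(I)c(OCc2ccc(OCc3ccccc3)c(OC)c2)c(OC)c1 | intermediate
5 | (R)-(4-{[4-(benzyloxy)-3-methoxybenzyl]oxy}-3-iodo-5-methoxyphenyl)[(S)-oxiran-2-yl]methanol | O[C@H](c1cc(I)c(OCc2ccc(OCc3ccccc3)c(OC)c2)c(OC)c1)[C@@H]1CO1 | intermediate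
6 | 4-(benzyloxy)-3,5-dimethoxybenzaldehyde | O=Cc1cc(OC)c(OCc2ccccc2)c(OC)c1 | starting material
7 | (±)-1-[4-(benzyloxy)-3,5-dimethoxyphenyl]prop-2-en-1-ol | C=CC(O)c1cc(OC)c(OCc2ccccc2)c(OC)c1 | intermediate
8 | (E)-2-(benzyloxy)-5-(3-bromoprop-1-en-1-yl)-1,3-dimethoxybenzene | BrC/C=C/c1cc(OC)c(OCc2ccccc2)c(OC)c1 | intermediate
9 | (S)-2-[(R)-(4-{[4-(benzyloxy)-3-methoxybenzyl]oxy}-3-iodo-5-methoxyphenyl){[(E)-3-(4-(benzyloxy)-3,5-dimethoxyphenyl)prop-2-en-1-yl]oxy}methyl]oxirane | COc1cc(/C=C/CO[C@H](c2cc(I)c(OCc3ccc(OCc4ccccc4)c(OC)c3)c(OC)c2)[C@@H]2CO2)cc(OC)c1OCc1ccccc1 | intermediate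
10 | chlorobis(cyclopentadienyl)titanium alkoxide of [(2S,3R,4R)-2-Ar1-4-(Ar2-iodomethyl)tetrahydrofuran-3-yl]methanol, both epimers at CHI (Cp drawn η1) | COc1cc([C@H]2OC[C@H](C(I)c3cc(OC)c(OCc4ccccc4)c(OC)c3)[C@@H]2CO[Ti](Cl)(C2C=CC=C2)C2C=CC=C2)cc(I)c1OCc1ccc(OCc2ccccc2)c(OC)c1 | intermediate
11 | (1S,3aR,4S,6aR)-1-(4-{[4-(benzyloxy)-3-methoxybenzyl]oxy}-3-iodo-5-methoxyphenyl)-4-[4-(benzyloxy)-3,5-dimethoxyphenyl]tetrahydro-1H,3H-furo[3,4-c]furan | COc1cc([C@H]2OC[C@H]3[C@@H]2CO[C@@H]3c2cc(OC)c(OCc3ccccc3)c(OC)c2)cc(I)c1OCc1ccc(OCc2ccccc2)c(OC)c1 | intermediate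
12 | ethyl 2-diazo-2-{2-[(4-benzyloxy-3-methoxybenzyl)oxy]-3-methoxy-5-[(1S,3aR,4S,6aR)-4-(4-benzyloxy-3,5-dimethoxyphenyl)tetrahydro-1H,3H-furo[3,4-c]furan-1-yl]phenyl}acetate | COc1cc([C@H]2OC[C@H]3[C@@H]2CO[C@@H]3c2cc(OC)c(OCc3ccccc3)c(OC)c2)cc(C(=[N+]=[N-])C(=O)OCC)c1OCc1ccc(OCc2ccccc2)c(OC)c1 | intermediate
13 | ethyl (2S,3R)-2-[4-(benzyloxy)-3-methoxyphenyl]-5-[(1S,3aR,4S,6aR)-4-(4-benzyloxy-3,5-dimethoxyphenyl)tetrahydro-1H,3H-furo[3,4-c]furan-1-yl]-7-methoxy-2,3-dihydro-1-benzofuran-3-carboxylate (cis) | COc1cc([C@H]2Oc3c(OC)cc([C@H]4OC[C@H]5[C@@H]4CO[C@@H]5c4cc(OC)c(OCc5ccccc5)c(OC)c4)cc3[C@H]2C(=O)OCC)ccc1OCc1ccccc1 | intermediate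
14 | {(2S,3S)-2-[4-(benzyloxy)-3-methoxyphenyl]-5-[(1S,3aR,4S,6aR)-4-(4-benzyloxy-3,5-dimethoxyphenyl)tetrahydro-1H,3H-furo[3,4-c]furan-1-yl]-7-methoxy-2,3-dihydro-1-benzofuran-3-yl}methanol (cis) | COc1cc([C@H]2Oc3c(OC)cc([C@H]4OC[C@H]5[C@@H]4CO[C@@H]5c4cc(OC)c(OCc5ccccc5)c(OC)c4)cc3[C@H]2CO)ccc1OCc1ccccc1 | intermediate
15 | 4-[(2S,3S)-5-{(1S,3aR,4S,6aR)-4-(4-hydroxy-3,5-dimethoxyphenyl)tetrahydro-1H,3H-furo[3,4-c]furan-1-yl}-3-(hydroxymethyl)-7-methoxy-2,3-dihydro-1-benzofuran-2-yl]-2-methoxyphenol | COc1cc([C@H]2Oc3c(OC)cc([C@H]4OC[C@H]5[C@@H]4CO[C@@H]5c4cc(OC)c(O)c(OC)c4)cc3[C@H]2CO)ccc1O | target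

Total step count: 11. Longest linear sequence: 9 steps (1, 2, 3, 6, 7, 8, 9, 10, 11); steps 4 and 5 form the side branch.

Steps most likely to fail

Step 9. The chiral carboxylate may fail to discriminate the two diastereotopic C–H bonds of so large and ether-rich a substrate, so that both cis ring diastereomers form. The fallback gives up catalyst control and uses the stereocentres already present as the resolving element. It sets out from 12: cyclisation with the achiral, bulky dirhodium tetrakis(triphenylacetate) (CH2Cl2, −40 °C) should give 13 together with its cis-(2R,3S) ring diastereomer F3. Because the furofuran is enantiopure, these two are diastereomers and are separated by chromatography (or, if needed, after DIBAL-H reduction as the alcohols). The route is rejoined at 13.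

Step 7. The cascade may stop after the first ring: the benzylic radical or titanium species can be reduced or lose HI before iodine intercepts it, so the second ring does not close in the pot. The fallback splits the cascade and moves the second closure to a hydroxyl-directed C–H etherification. It sets out from 9: Cp2TiCl alone (Cp2TiCl2, Zn, THF, rt), followed by aqueous NaH2PO4 work-up, should give the lariciresinol-type alcohol [(2S,3R,4R)-2-Ar1-4-(Ar2-methyl)tetrahydrofuran-3-yl]methanol F1. Lead tetraacetate (CaCO3, benzene, reflux) then converts the primary hydroxyl into an alkoxy radical; 1,5-hydrogen transfer from the cis-disposed benzylic CH2, oxidation of the benzylic radical to the cation and capture by the hydroxyl on the convex face return the route to 11.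

Step 8. Decomposition of the diazoacetate at palladium (carbene dimerisation, azine formation) may outrun coupling at the ortho-alkoxy aryl iodide. The fallback brings in the two-carbon unit as a zinc enolate and creates the diazo group afterwards. It sets out from 11: coupling with the Reformatsky reagent BrZnCH2CO2Et (Pd2(dba)3, XPhos, THF, 60 °C) should give the arylacetate ethyl 2-{2-[(4-benzyloxy-3-methoxybenzyl)oxy]-3-methoxy-5-[furofuranyl]phenyl}acetate F2. Regitz diazo transfer (p-acetamidobenzenesulfonyl azide, DBU, MeCN, 0 °C) returns the route to 12.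

Further compounds
F1 | step 7 | [(2S,3R,4R)-4-[4-(benzyloxy)-3,5-dimethoxybenzyl]-2-(4-{[4-(benzyloxy)-3-methoxybenzyl]oxy}-3-iodo-5-methoxyphenyl)tetrahydrofuran-3-yl]methanol | COc1cc([C@H]2OC[C@H](Cc3cc(OC)c(OCc4ccccc4)c(OC)c3)[C@@H]2CO)cc(I)c1OCc1ccc(OCc2ccccc2)c(OC)c1
F2 | step 8 | ethyl 2-{2-[(4-benzyloxy-3-methoxybenzyl)oxy]-3-methoxy-5-[(1S,3aR,4S,6aR)-4-(4-benzyloxy-3,5-dimethoxyphenyl)tetrahydro-1H,3H-furo[3,4-c]furan-1-yl]phenyl}acetate | COc1cc([C@H]2OC[C@H]3[C@@H]2CO[C@@H]3c2cc(OC)c(OCc3ccccc3)c(OC)c2)cc(CC(=O)OCC)c1OCc1ccc(OCc2ccccc2)c(OC)c1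
F3 | step 9 | ethyl (2R,3S)-2-[4-(benzyloxy)-3-methoxyphenyl]-5-[(1S,3aR,4S,6aR)-4-(4-benzyloxy-3,5-dimethoxyphenyl)tetrahydro-1H,3H-furo[3,4-c]furan-1-yl]-7-methoxy-2,3-dihydro-1-benzofuran-3-carboxylate (cis ring diastereomer of 13) | COc1cc([C@@H]2Oc3c(OC)cc([C@H]4OC[C@H]5[C@@H]4CO[C@@H]5c4cc(OC)c(OCc5ccccc5)c(OC)c4)cc3[C@@H]2C(=O)OCC)ccc1OCc1ccccc1
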